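No earlier run stands at the temperature of beta, alpha or epsilon, so none of their yields can be read off; a rule for carrying a rate across temperature has to be built.

| flask | starting material | coupling partner | temperature | remark | time |
|---|---|---|---|---|---|
| south-west | 0.070 M | 2 equiv | 35 °C | run made earlier |  |
| east | 0.11 M | 2 equiv | 68 °C | run made earlier |  |
| north-west | 0.050 M | 1 equiv | 35 °C | run made earlier |  |
| beta | 0.050 M | 2.00 equiv | 20 °C |  | 2.0 h |
| alpha | 0.050 M | 2.00 equiv | 80 °C |  | 2.0 h |
| epsilon | 0.050 M | 2.00 equiv | 50 °C |  | 2.0 h |

| south-west: time / min | south-west: target / % | east: time / min | east: target / % | north-west: time / min | north-west: target / % |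
|---|---|---|---|---|---|
| 10.0 | 5 | 2.00 | 15 | 3.00 | 0 |
| 20.0 | 9 | 4.00 | 27 | 6.00 | 1 |
| 25.0 | 13 | 5.00 | 34 | 15.0 | 2 |
| 40.0 | 21 | 8.00 | 44 | 40.0 | 7 |

(each reading ± 1.5 percentage points)

- what is said of target includes crystals
- crystals is a solid; its amount is given per volume of the solution
- what was read earlier has a scatter of 1.5 percentage points, one standard deviation
- steps that have been proposed: starting material <-> reactive form; crystals <-> target; coupling partner + reactive form -> target

- the flask that comes out highest in amount of target, in percent of the starting material charged, or "all alike" when all lie within 1.5 percentage points (beta / alpha / epsilon / all alike)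
- target at the end, in percent of the starting material charged, beta
- target at the end, in percent of the starting material charged, alpha
- target at the end, in percent of the starting material charged, epsilon

First instants: the proposed first step turns starting material into reactive form, but north-west reads 0% at 3.00 min, with a scatter of 1.5 percentage points, so that reading cannot tell whether a start-up occurs. The share of that step stays lumped in an apparent second-order constant k, with rate = k × starting material × coupling partner. At 35 °C and 40.0 min, the south-west reading is 3.00 times the north-west reading, a ratio that carries the scatter, and the south-west partner concentration is 2.80 times that of north-west.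

Middle: in this lumped rate, both reagents fall together as target forms. With c the starting concentration of starting material, y the target as a fraction (crystals included) and partner at 2 equiv, integration gives x = k·c·t = ln[(1 − y/2)/(1 − y)]. The last readings of south-west and east give, as values read with their scatter,

k at 35 °C = 7.43 × 10⁻⁴ M⁻¹ s⁻¹

k at 68 °C = 0.00628 M⁻¹ s⁻¹

In powers of ten, the decade width w, the temperature rise that multiplies k by ten, reads

w = 35.6 K

End: k = k(35 °C) × 10^(ΔT/w), and y = (e^x − 1)/(e^x − 0.5), with starting material the limiting reagent.

beta: x = 0.101, y = 17.6%

epsilon: x = 0.705, y = 67.2%

alpha: x = 4.91, y = 99.6%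

The forecast, by “Fitting second-order kinetics”, names alpha, with beta 14%, alpha 98% and epsilon 67%, and for beta it stands below this reckoning's 17.6%.

Beta gives 13.8%, epsilon 69.3% and alpha 99.6%, the highest.

    starting material ⇌ reactive form (K = 0.340, k = 0.0380 s⁻¹, Ea = 80.0 kJ mol⁻¹, ΔH = −1.00 kJ mol⁻¹)
    crystals ⇌ target, rate k2*(cs2 - [target]) while solid is left; crystals form when [target] > cs2 (solubility = 4.90 mM, k = 0.150 s⁻¹)
    coupling partner + reactive form → target (k = 0.00830 M⁻¹ s⁻¹, Ea = 60.0 kJ mol⁻¹)
    (constants at 50 °C)

Alpha moves by 5 points with its time cut to 0.928 h or its partner cut to 1.35 equiv. A repeat of beta at 45 °C has x = 0.511 by the decade width, so y = 57.1%, and that flask gives 58.5%.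

(The earlier runs and the new flask were generated by integration with constants of no real substance; noise was put on by code.)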